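**Retrosynthetic overview**
- Rings A and B are bought as phloroglucinol (1) and 3-bromo-4-hydroxyphenylacetic acid (2). Only ring C is built, by C-acylation (ketone 3) and C1 insertion/cyclisation to bromoisoflavone 4, which is masked as bis-silyl ether 5.
- Side chain C–C bond: disconnect ArCH2–C(=O) to aryl bromide 5 and the dienolate of methyl isopropenyl ketone (6), used as silyl dienol ether 7 through tin dienolate 8, giving α-methylene ketone 9 (new Pd α'-arylation).
- Stereocentre: ketone 9 → (R)-alcohol 10 by oxazaborolidine-catalysed (CBS) borane reduction, the metal-free asymmetric key step.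
- Last disconnection: the two O–Si bonds of 10, giving target 11.
- Ring order: A and B preformed; ring C is the first and only ring made (step 1).

Assumption: the target stereocentre is (R) as read from the given SMILES, and catalogue chemicals 1, 2 and 6 count as commercially available.

**Step 1**
Reactants: 1 phloroglucinol (benzene-1,3,5-triol); 2 2-(3-bromo-4-hydroxyphenyl)acetic acid
Product: 4 3-(3-bromo-4-hydroxyphenyl)-5,7-dihydroxy-4H-chromen-4-one (3'-bromogenistein), via deoxybenzoin 3 (not isolated)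
Conditions: BF3·OEt2 (solvent), 85 °C, 2 h; then DMF, MsCl, 75 °C, 3 h; aq. NaOAc work-up
Reagents that add atoms: N,N-dimethylformamide, CN(C)C=O (supplies C-2)
Why: BF3-promoted Friedel–Crafts C-acylation of the symmetric, electron-rich triol gives deoxybenzoin 3, whose active methylene is formylated by the DMF/MsCl (Vilsmeier-type) reagent and cyclises with loss of dimethylamine to close ring C (one-pot deoxybenzoin isoflavone synthesis); no stereocentre is formed.

**Step 2**
Reactants: 4 3-(3-bromo-4-hydroxyphenyl)-5,7-dihydroxy-4H-chromen-4-one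
Product: 5 3-{3-bromo-4-[(triisopropylsilyl)oxy]phenyl}-5-hydroxy-7-[(triisopropylsilyl)oxy]-4H-chromen-4-one
Conditions: i-Pr3SiCl (2.4 equiv), imidazole (5 equiv), DMF, 0 °C to rt
Reagents that add atoms: chlorotriisopropylsilane, CC(C)[Si](Cl)(C(C)C)C(C)C
Why: Silyl ether formation occurs at the acidic 7- and 4'-phenols only, because the 5-OH is hydrogen-bonded to the C-4 carbonyl and stays free.

**Step 3**
Reactants: 6 3-methylbut-3-en-2-one (methyl isopropenyl ketone)
Product: 7 trimethyl[(3-methylbuta-1,3-dien-2-yl)oxy]silane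
Conditions: Me3SiOTf (1.1 equiv), Et3N (1.3 equiv), Et2O, 0 °C; distil, use fresh
Reagents that add atoms: trimethylsilyl trifluoromethanesulfonate, C[Si](C)(C)OS(=O)(=O)C(F)(F)F
Why: Soft enolisation/O-silylation (silyl enol ether formation) can only take place at the acetyl methyl, the sole enolisable position, giving the cross-conjugated 2-silyloxy diene.

**Step 4**
Reactants: 5 3-{3-bromo-4-[(triisopropylsilyl)oxy]phenyl}-5-hydroxy-7-[(triisopropylsilyl)oxy]-4H-chromen-4-one; 7 trimethyl[(3-methylbuta-1,3-dien-2-yl)oxy]silane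
Product: 9 5-hydroxy-3-{3-(3-methyl-2-oxobut-3-en-1-yl)-4-[(triisopropylsilyl)oxy]phenyl}-7-[(triisopropylsilyl)oxy]-4H-chromen-4-one, via tin dienolate 8 (not isolated)
Conditions: Pd(OAc)2 (5 mol%), P(t-Bu)3 (10 mol%), Bu3SnF (2.6 equiv), 7 (2.6 equiv; one equivalent is sacrificed to the free 5-OH), BHT (cat.), toluene, 80 °C
Reagents that add atoms: tributyltin fluoride, CCCC[Sn](F)(CCCC)CCCC (its tin is carried by 8 only and is lost before 9)
Why: Proposed new method: Bu3SnF turns silyl dienol ether 7 into tin dienolate 8, which transmetalates onto the ArPdBr formed by oxidative addition of 5 to zerovalent palladium; the C-bound palladium enolate has no β-hydrogen and the cross-conjugated dienolate has a single nucleophilic carbon (the former acetyl CH2), so reductive elimination can only forge the ArCH2–C(=O) bond and release the α-methylene ketone; the closest known reaction type is the palladium-catalysed, tin-fluoride-mediated α-arylation of methyl-ketone silyl enol ethers with aryl bromides, which to my knowledge has not been shown for a 2-silyloxy-1,3-diene or on an isoflavone bromide.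

**Step 5**
Reactants: 9 5-hydroxy-3-{3-(3-methyl-2-oxobut-3-en-1-yl)-4-[(triisopropylsilyl)oxy]phenyl}-7-[(triisopropylsilyl)oxy]-4H-chromen-4-one
Product: 10 5-hydroxy-3-{3-[(2R)-2-hydroxy-3-methylbut-3-en-1-yl]-4-[(triisopropylsilyl)oxy]phenyl}-7-[(triisopropylsilyl)oxy]-4H-chromen-4-one
Conditions: (S)-2-methyl-CBS-oxazaborolidine (20 mol%), catecholborane (3 equiv), toluene/CH2Cl2, −78 °C; MeOH quench
Reagents that add atoms: none
Why: CBS reduction: the ketone binds the ring boron of the (S)-oxazaborolidine anti to the α-branched isopropenyl group (large) and syn to CH2Ar (small), and intramolecular hydride delivery from the N-bound catecholborane gives the (R)-carbinol (same sense as acetophenone to (R)-1-phenylethanol), with 1,2-selectivity at −78 °C and the chromone carbonyl masked in situ as its 5-O-boryl chelate.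

**Step 6**
Reactants: 10 5-hydroxy-3-{3-[(2R)-2-hydroxy-3-methylbut-3-en-1-yl]-4-[(triisopropylsilyl)oxy]phenyl}-7-[(triisopropylsilyl)oxy]-4H-chromen-4-one
Product: 11 5,7-dihydroxy-3-{4-hydroxy-3-[(2R)-2-hydroxy-3-methylbut-3-en-1-yl]phenyl}-4H-chromen-4-one
Conditions: Bu4NF (2.5 equiv), AcOH (2.5 equiv), THF, 0 °C
Reagents that add atoms: none
Why: Fluoride-mediated desilylation of the two aryl silyl ethers under buffered, non-acidic conditions leaves the acid-sensitive ortho-hydroxyaryl allylic alcohol and its stereocentre untouched.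

**Compound list**
1 | phloroglucinol (benzene-1,3,5-triol) | Oc1cc(O)cc(O)c1 | starting material
2 | 2-(3-bromo-4-hydroxyphenyl)acetic acid | OC(=O)Cc1ccc(O)c(Br)c1 | starting material
3 | 2-(3-bromo-4-hydroxyphenyl)-1-(2,4,6-trihydroxyphenyl)ethan-1-one (deoxybenzoin, not isolated) | O=C(Cc1ccc(O)c(Br)c1)c1c(O)cc(O)cc1O | intermediate
4 | 3-(3-bromo-4-hydroxyphenyl)-5,7-dihydroxy-4H-chromen-4-one | O=c1c(-c2ccc(O)c(Br)c2)coc2cc(O)cc(O)c12 | intermediate
5 | 3-{3-bromo-4-[(triisopropylsilyl)oxy]phenyl}-5-hydroxy-7-[(triisopropylsilyl)oxy]-4H-chromen-4-one | O=c1c(-c2ccc(O[Si](C(C)C)(C(C)C)C(C)C)c(Br)c2)coc2cc(O[Si](C(C)C)(C(C)C)C(C)C)cc(O)c12 | intermediate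
6 | 3-methylbut-3-en-2-one | CC(=O)C(C)=C | starting material
7 | trimethyl[(3-methylbuta-1,3-dien-2-yl)oxy]silane | C=C(C)C(=C)O[Si](C)(C)C | intermediate
8 | tributyl[(3-methylbuta-1,3-dien-2-yl)oxy]stannane (tin dienolate, not isolated) | C=C(C)C(=C)O[Sn](CCCC)(CCCC)CCCC | intermediate
9 | 5-hydroxy-3-{3-(3-methyl-2-oxobut-3-en-1-yl)-4-[(triisopropylsilyl)oxy]phenyl}-7-[(triisopropylsilyl)oxy]-4H-chromen-4-one | C=C(C)C(=O)Cc1cc(-c2coc3cc(O[Si](C(C)C)(C(C)C)C(C)C)cc(O)c3c2=O)ccc1O[Si](C(C)C)(C(C)C)C(C)C | intermediate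
10 | 5-hydroxy-3-{3-[(2R)-2-hydroxy-3-methylbut-3-en-1-yl]-4-[(triisopropylsilyl)oxy]phenyl}-7-[(triisopropylsilyl)oxy]-4H-chromen-4-one | C=C(C)[C@H](O)Cc1cc(-c2coc3cc(O[Si](C(C)C)(C(C)C)C(C)C)cc(O)c3c2=O)ccc1O[Si](C(C)C)(C(C)C)C(C)C | intermediate
11 | 5,7-dihydroxy-3-{4-hydroxy-3-[(2R)-2-hydroxy-3-methylbut-3-en-1-yl]phenyl}-4H-chromen-4-one | C=C(C)[C@H](O)Cc1cc(-c2coc3cc(O)cc(O)c3c2=O)ccc1O | target

**Totals**
Total steps: 6. Longest linear sequence: 5 (steps 1, 2, 4, 5, 6; step 3 is a one-step side branch).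

**Three steps most likely to fail, with fallbacks**

Step 4 (the proposed new arylation) may fail through polymerisation of the dienolate, Michael addition to 9, or slow coupling at the hindered bromide. The fallback uses known chemistry only, sets out from 5 and comes back at 10, bypassing 9. Linear-selective Negishi coupling of 5 with Me2C=CHCH2ZnBr (Pd(OAc)2/CPhos, THF, rt) gives the prenyl arene 5-hydroxy-3-{3-(3-methylbut-2-en-1-yl)-4-[(triisopropylsilyl)oxy]phenyl}-7-[(triisopropylsilyl)oxy]-4H-chromen-4-one F1. Shi epoxidation with the D-fructose-derived ketone catalyst (KHSO5 as Oxone, K2CO3 buffer pH 10.5, Bu4NHSO4, MeCN/dimethoxymethane/H2O, 0 °C) gives 3-{3-{[(2R)-3,3-dimethyloxiran-2-yl]methyl}-4-[(triisopropylsilyl)oxy]phenyl}-5-hydroxy-7-[(triisopropylsilyl)oxy]-4H-chromen-4-one F2; the (R) sense is predicted from the spiro transition-state model by analogy with trans-β-methylstyrene. Al(OiPr)3 in toluene at 110 °C then isomerises the epoxide towards a methyl group without breaking the secondary C–O bond, giving 10 with retention.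

Step 5 (CBS reduction) may give insufficient ee because isopropenyl and CH2Ar are not very different in size, or may be slowed by catalyst binding to the chromone. The fallback sets out from 9 and comes back at 10. Luche reduction (NaBH4, CeCl3·7H2O, MeOH, −78 °C) gives the racemic alcohol rac-5-hydroxy-3-{3-(2-hydroxy-3-methylbut-3-en-1-yl)-4-[(triisopropylsilyl)oxy]phenyl}-7-[(triisopropylsilyl)oxy]-4H-chromen-4-one F3. Acylative kinetic resolution with a chiral isothiourea organocatalyst (HyperBTM, isobutyric anhydride, i-Pr2NEt, CHCl3, 0 °C; catalyst antipode chosen so that the (S)-alcohol is acylated) gives the (S)-isobutyrate (2S)-1-{5-(5-hydroxy-4-oxo-7-[(triisopropylsilyl)oxy]-4H-chromen-3-yl)-2-[(triisopropylsilyl)oxy]phenyl}-3-methylbut-3-en-2-yl 2-methylpropanoate F4 and leaves the (R)-alcohol, which is 10 (at most 50%). The same resolution can also upgrade a partially enriched CBS product.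

Step 1 (one-pot acylation/ring closure) may give a low yield if acylation is incomplete or the polar product is hard to purify. The fallback sets out from 1 and comes back at 3, now isolated. Houben–Hoesch acylation of 1 with purchased 2-(3-bromo-4-hydroxyphenyl)acetonitrile F5 (HCl gas, ZnCl2, Et2O, 0 °C) precipitates the ketiminium salt 2-(3-bromo-4-hydroxyphenyl)-1-(2,4,6-trihydroxyphenyl)ethan-1-iminium chloride F6. Hydrolysis in boiling water gives pure 3, which is cyclised to 4 in a separate operation (BF3·OEt2, DMF, MsCl, 75 °C).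

**Further compounds**
F1 | step 4 | 5-hydroxy-3-{3-(3-methylbut-2-en-1-yl)-4-[(triisopropylsilyl)oxy]phenyl}-7-[(triisopropylsilyl)oxy]-4H-chromen-4-one | CC(C)=CCc1cc(-c2coc3cc(O[Si](C(C)C)(C(C)C)C(C)C)cc(O)c3c2=O)ccc1O[Si](C(C)C)(C(C)C)C(C)C
F2 | step 4 | 3-{3-{[(2R)-3,3-dimethyloxiran-2-yl]methyl}-4-[(triisopropylsilyl)oxy]phenyl}-5-hydroxy-7-[(triisopropylsilyl)oxy]-4H-chromen-4-one | CC1(C)O[C@@H]1Cc1cc(-c2coc3cc(O[Si](C(C)C)(C(C)C)C(C)C)cc(O)c3c2=O)ccc1O[Si](C(C)C)(C(C)C)C(C)C
F3 | step 5 | rac-5-hydroxy-3-{3-(2-hydroxy-3-methylbut-3-en-1-yl)-4-[(triisopropylsilyl)oxy]phenyl}-7-[(triisopropylsilyl)oxy]-4H-chromen-4-one (racemate) | C=C(C)C(O)Cc1cc(-c2coc3cc(O[Si](C(C)C)(C(C)C)C(C)C)cc(O)c3c2=O)ccc1O[Si](C(C)C)(C(C)C)C(C)C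
F4 | step 5 | (2S)-1-{5-(5-hydroxy-4-oxo-7-[(triisopropylsilyl)oxy]-4H-chromen-3-yl)-2-[(triisopropylsilyl)oxy]phenyl}-3-methylbut-3-en-2-yl 2-methylpropanoate | C=C(C)[C@@H](OC(=O)C(C)C)Cc1cc(-c2coc3cc(O[Si](C(C)C)(C(C)C)C(C)C)cc(O)c3c2=O)ccc1O[Si](C(C)C)(C(C)C)C(C)C
F5 | step 1 | 2-(3-bromo-4-hydroxyphenyl)acetonitrile (purchased) | N#CCc1ccc(O)c(Br)c1
F6 | step 1 | 2-(3-bromo-4-hydroxyphenyl)-1-(2,4,6-trihydroxyphenyl)ethan-1-iminium chloride | [NH2+]=C(Cc1ccc(O)c(Br)c1)c1c(O)cc(O)cc1O.[Cl-]
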